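The route disconnects the C2–C3 bond of the dihydropyran ring (ring C) of the flavan. C2 carries the ring oxygen O1 and aryl ring B, which is the substitution pattern of an aryl ester carbon, and C4–C3 is the inner part of an allyl group ortho to O1 on ring A. A Tebbe-mediated tandem ester methylenation/ring-closing olefin metathesis therefore turns a 2-allylaryl benzoate into the 2-aryl-4H-chromene in one operation, forging C2=C3 and closing ring C. Iridium-catalysed asymmetric hydrogenation then sets C2 (S). The remote (R)-diarylmethine comes earlier from a rhodium-catalysed asymmetric conjugate arylation of a chalcone, and benzyl ethers are removed at the end.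

Key step: step 12

Remark on numbering: flavan numbering is used (O1, C2, C3, C4, C4a to C8a). Ring A is the benzo ring of the chromane, ring C its pyran ring, ring B the aryl group on C2, ring D the 4-hydroxyphenyl group and ring E the 4-hydroxy-2-methoxyphenyl group.

Assumption: the two stereocentres are too far apart to influence each other, so each is set by catalyst control, and in steps 5 and 13 the ligand enantiomer used is the one that gives the configuration drawn.

Step 1
Reactants: 1 5-bromo-2,4-dihydroxybenzaldehyde
Product: 2 5-bromo-2-hydroxy-4-(methoxymethoxy)benzaldehyde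
Conditions: MOMCl (1.05 equiv), K2CO3, acetone, 0 to 25 °C
Reagents that add atoms: chloromethyl methyl ether (MOMCl), COCCl
Why: Williamson-type O-alkylation in which the 4-OH (para to the aldehyde, not hydrogen-bonded) is the more acidic and more accessible phenol, whereas the 2-OH is held in a hydrogen bond to the aldehyde, so one equivalent of MOMCl should mask the future O1 selectively.

Step 2
Reactants: 2 5-bromo-2-hydroxy-4-(methoxymethoxy)benzaldehyde
Product: 3 2-(benzyloxy)-5-bromo-4-(methoxymethoxy)benzaldehyde
Conditions: BnBr, K2CO3, DMF, 60 °C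
Reagents that add atoms: benzyl bromide, BrCc1ccccc1
Why: Williamson etherification of the remaining chelated phenol under more forcing conditions should place the benzyl ether on the future O7, and the MOM acetal is stable to base.

Step 3
Reactants: 4 1-[4-(benzyloxy)-2-hydroxyphenyl]ethan-1-one
Product: 5 1-[4-(benzyloxy)-2-methoxyphenyl]ethan-1-one
Conditions: MeI, K2CO3, DMF, 40 °C
Reagents that add atoms: iodomethane, CI
Why: Williamson methylation of the chelated ortho-phenol should give the ring E ketone with its final methoxy group.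

Step 4
Reactants: 3 2-(benzyloxy)-5-bromo-4-(methoxymethoxy)benzaldehyde; 5 1-[4-(benzyloxy)-2-methoxyphenyl]ethan-1-one
Product: 6 (E)-chalcone carrying ring A (2-benzyloxy-5-bromo-4-methoxymethoxyphenyl) at the β-carbon and ring E at the carbonyl group
Conditions: KOH, EtOH/THF, 25 °C
Reagents that add atoms: none
Why: Claisen–Schmidt condensation (aldol addition, then E1cB dehydration) of a non-enolisable aldehyde with a methyl ketone should give the conjugated enone as the thermodynamically preferred E isomer, and all ethers are base-stable.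

Step 5
Reactants: 6 (E)-chalcone; 7 [4-(benzyloxy)phenyl]boronic acid
Product: 8 (3R)-3-[2-(benzyloxy)-5-bromo-4-(methoxymethoxy)phenyl]-1-[4-(benzyloxy)-2-methoxyphenyl]-3-[4-(benzyloxy)phenyl]propan-1-one
Conditions: [RhCl(C2H4)2]2 (2.5 mol %), chiral diene 2,5-diphenylbicyclo[2.2.2]octa-2,5-diene (5.5 mol %, enantiomer that gives 3R), KOH (0.5 equiv), dioxane/H2O 10:1, 50 °C
Reagents that add atoms: none
Why: Rhodium-catalysed asymmetric 1,4-addition of an arylboronic acid to an enone (Hayashi–Miyaura reaction), in which the aryl–rhodium species formed by transmetalation inserts the enone C=C inside the pocket of the C2-symmetric diene, which selects the β-face and should set the diarylmethine as R; the aryl bromide should not undergo oxidative addition to monovalent rhodium at this temperature.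

Step 6
Reactants: 8 (3R)-β,β-diaryl ketone
Product: 9 5-(benzyloxy)-2-bromo-4-[(1R)-3-[4-(benzyloxy)-2-methoxyphenyl]-1-[4-(benzyloxy)phenyl]propyl]phenol
Conditions: Et3SiH (6 equiv), CF3CO2H/CH2Cl2 1:3, 0 to 25 °C
Reagents that add atoms: none
Why: Ionic hydrogenation, in which the protonated ketone and then the benzylic cation (stabilised by the ortho-methoxy and para-benzyloxy groups of ring E) take two hydrides from the silane to give CH2, while the acid cleaves the MOM acetal and the silane reduces the methoxymethyl cation; the stereocentre carries no leaving group and is not enolisable after this step, so it should be retained.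

Step 7
Reactants: 10 methyl 2,5-dihydroxybenzoate
Product: 11 methyl 5-(benzyloxy)-2-hydroxybenzoate
Conditions: BnBr (1.05 equiv), K2CO3, acetone, reflux
Reagents that add atoms: benzyl bromide, BrCc1ccccc1
Why: Williamson etherification that should be selective for the 5-OH, because the 2-OH is hydrogen-bonded to the ester carbonyl and much less nucleophilic.

Step 8
Reactants: 11 methyl 5-(benzyloxy)-2-hydroxybenzoate
Product: 12 methyl 5-(benzyloxy)-2-methoxybenzoate
Conditions: MeI, K2CO3, DMF, 50 °C
Reagents that add atoms: iodomethane, CI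
Why: Williamson methylation of the chelated phenol under more forcing conditions should install the 2-methoxy group of ring B.

Step 9
Reactants: 12 methyl 5-(benzyloxy)-2-methoxybenzoate
Product: 13 5-(benzyloxy)-2-methoxybenzoic acid
Conditions: LiOH·H2O, THF/H2O, 40 °C; then aq. HCl
Reagents that add atoms: lithium hydroxide (its oxygen ends in the carboxyl group), [Li+].[OH-]
Why: Saponification by acyl substitution at the methyl ester should give the ring B acid, and aryl ethers are inert.

Step 10
Reactants: 9 bromophenol; 13 5-(benzyloxy)-2-methoxybenzoic acid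
Product: 14 5-(benzyloxy)-2-bromo-4-[(1R)-3-[4-(benzyloxy)-2-methoxyphenyl]-1-[4-(benzyloxy)phenyl]propyl]phenyl 5-(benzyloxy)-2-methoxybenzoate
Conditions: EDC·HCl, DMAP, CH2Cl2, 25 °C
Reagents that add atoms: none
Why: Steglich esterification through the O-acylisourea and the acylpyridinium ion should acylate the only free hydroxyl group, the future O1, and thereby join O1 to the future C2.

Step 11
Reactants: 14 bromoaryl ester
Product: 15 2-allyl-5-(benzyloxy)-4-[(1R)-3-[4-(benzyloxy)-2-methoxyphenyl]-1-[4-(benzyloxy)phenyl]propyl]phenyl 5-(benzyloxy)-2-methoxybenzoate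
Conditions: allylSnBu3, Pd(PPh3)4 (5 mol %), toluene, 100 °C
Reagents that add atoms: allyltributylstannane, C=CC[Sn](CCCC)(CCCC)CCCC
Why: Stille coupling (oxidative addition of zerovalent palladium into the C–Br bond, transmetalation, reductive elimination) should place the allyl group exactly at the future C4a, and the neutral conditions spare the aryl ester.

Step 12
Reactants: 15 2-allylaryl benzoate
Product: 17 7-(benzyloxy)-2-[5-(benzyloxy)-2-methoxyphenyl]-6-[(1R)-3-[4-(benzyloxy)-2-methoxyphenyl]-1-[4-(benzyloxy)phenyl]propyl]-4H-chromene, via acyclic enol ether 16 (not isolated)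
Conditions: Cp2Ti(μ-Cl)(μ-CH2)AlMe2 (Tebbe reagent, 4 equiv), THF, 25 °C, then reflux; aq. NaOH quench, basic alumina
Reagents that add atoms: none
Why: The titanium methylidene released from the Tebbe reagent first methylenates the only carbonyl group, the aryl ester, through an oxatitanacyclobutane to give enol ether 16; at reflux a second methylidene exchanges with the terminal allyl olefin to a titanium alkylidene at C3, which adds across the enol ether C2=CH2 and cycloreverts, so that C2=C3 is formed and ethylene is lost (the methylene carbon of the reagent does not remain in 17). The closest known reaction type is the tandem ester methylenation/ring-closing olefin metathesis of olefinic esters to cyclic enol ethers with excess Tebbe reagent, applied here to an aryl ester and an ortho-allyl group. Ring C is closed as a six-membered ring by ring-closing metathesis, the new bond being the endocyclic enol ether double bond C2=C3, with O1–C2 already in place from the ester. No stereocentre is formed, because C2 leaves the step trigonal; its configuration is set in step 13. The step needs chemoselectivity (one carbonyl group and one olefin only, secured by the removal of the ketone in step 6 and by benzyl and methyl ethers as the only other functions) and ring-size fidelity (the olefin must stay allylic, since migration to the styrenyl position would lead to a benzofuran), which the non-acidic titanium conditions and the ortho placement of the two reacting groups should secure.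

Step 13
Reactants: 17 2-aryl-4H-chromene
Product: 18 (2S)-7-(benzyloxy)-2-[5-(benzyloxy)-2-methoxyphenyl]-6-[(1R)-3-[4-(benzyloxy)-2-methoxyphenyl]-1-[4-(benzyloxy)phenyl]propyl]-3,4-dihydro-2H-chromene
Conditions: H2 (50 bar), [Ir(cod)(tBu-PHOX)][B(3,5-(CF3)2C6H3)4] (2 mol %, ligand enantiomer that gives 2S), CH2Cl2, 25 °C
Reagents that add atoms: none
Why: Iridium-catalysed asymmetric hydrogenation of a trisubstituted cyclic enol ether, in which the cationic N,P-ligated iridium hydride should deliver H2 to one face of C2=C3 under ligand control and so set C2 as S independently of the remote stereocentre; benzyl ethers and arenes are not reduced by this catalyst.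

Step 14
Reactants: 18 (2S)-flavan tetrabenzyl ether
Product: 19 (2S)-6-[(1R)-3-(4-hydroxy-2-methoxyphenyl)-1-(4-hydroxyphenyl)propyl]-2-(5-hydroxy-2-methoxyphenyl)-3,4-dihydro-2H-chromen-7-ol (CNP0239474.1)
Conditions: H2 (1 atm), Pd(OH)2/C, EtOAc/MeOH, 25 °C
Reagents that add atoms: none
Why: Hydrogenolysis of the four aryl benzyl ethers should free all phenols; under neutral conditions the cyclic benzylic C2–O1 bond and the diarylmethine C–H are cleaved far more slowly, so both stereocentres should be retained.

Compound list

1 | 5-bromo-2,4-dihydroxybenzaldehyde | O=Cc1cc(Br)c(O)cc1O | starting material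
2 | 5-bromo-2-hydroxy-4-(methoxymethoxy)benzaldehyde | O=Cc1cc(Br)c(OCOC)cc1O | intermediate
3 | 2-(benzyloxy)-5-bromo-4-(methoxymethoxy)benzaldehyde | O=Cc1cc(Br)c(OCOC)cc1OCc1ccccc1 | intermediate
4 | 1-[4-(benzyloxy)-2-hydroxyphenyl]ethan-1-one | CC(=O)c1ccc(OCc2ccccc2)cc1O | starting material
5 | 1-[4-(benzyloxy)-2-methoxyphenyl]ethan-1-one | COc1cc(OCc2ccccc2)ccc1C(C)=O | intermediate
6 | (E)-3-[2-(benzyloxy)-5-bromo-4-(methoxymethoxy)phenyl]-1-[4-(benzyloxy)-2-methoxyphenyl]prop-2-en-1-one | COc1cc(OCc2ccccc2)ccc1C(=O)/C=C/c1cc(Br)c(OCOC)cc1OCc1ccccc1 | intermediate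
7 | [4-(benzyloxy)phenyl]boronic acid | OB(O)c1ccc(OCc2ccccc2)cc1 | starting material
8 | (3R)-3-[2-(benzyloxy)-5-bromo-4-(methoxymethoxy)phenyl]-1-[4-(benzyloxy)-2-methoxyphenyl]-3-[4-(benzyloxy)phenyl]propan-1-one | COc1cc(OCc2ccccc2)ccc1C(=O)C[C@H](c1ccc(OCc2ccccc2)cc1)c1cc(Br)c(OCOC)cc1OCc1ccccc1 | intermediate
9 | 5-(benzyloxy)-2-bromo-4-[(1R)-3-[4-(benzyloxy)-2-methoxyphenyl]-1-[4-(benzyloxy)phenyl]propyl]phenol | COc1cc(OCc2ccccc2)ccc1CC[C@H](c1ccc(OCc2ccccc2)cc1)c1cc(Br)c(O)cc1OCc1ccccc1 | intermediate
10 | methyl 2,5-dihydroxybenzoate | COC(=O)c1cc(O)ccc1O | starting material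
11 | methyl 5-(benzyloxy)-2-hydroxybenzoate | COC(=O)c1cc(OCc2ccccc2)ccc1O | intermediate
12 | methyl 5-(benzyloxy)-2-methoxybenzoate | COC(=O)c1cc(OCc2ccccc2)ccc1OC | intermediate
13 | 5-(benzyloxy)-2-methoxybenzoic acid | OC(=O)c1cc(OCc2ccccc2)ccc1OC | intermediate
14 | 5-(benzyloxy)-2-bromo-4-[(1R)-3-[4-(benzyloxy)-2-methoxyphenyl]-1-[4-(benzyloxy)phenyl]propyl]phenyl 5-(benzyloxy)-2-methoxybenzoate | COc1cc(OCc2ccccc2)ccc1CC[C@H](c1ccc(OCc2ccccc2)cc1)c1cc(Br)c(OC(=O)c2cc(OCc3ccccc3)ccc2OC)cc1OCc1ccccc1 | intermediate
15 | 2-allyl-5-(benzyloxy)-4-[(1R)-3-[4-(benzyloxy)-2-methoxyphenyl]-1-[4-(benzyloxy)phenyl]propyl]phenyl 5-(benzyloxy)-2-methoxybenzoate | COc1cc(OCc2ccccc2)ccc1CC[C@H](c1ccc(OCc2ccccc2)cc1)c1cc(CC=C)c(OC(=O)c2cc(OCc3ccccc3)ccc2OC)cc1OCc1ccccc1 | intermediate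
16 | 1-[5-(benzyloxy)-2-methoxyphenyl]vinyl 2-allyl-5-(benzyloxy)-4-[(1R)-3-[4-(benzyloxy)-2-methoxyphenyl]-1-[4-(benzyloxy)phenyl]propyl]phenyl ether | COc1cc(OCc2ccccc2)ccc1CC[C@H](c1ccc(OCc2ccccc2)cc1)c1cc(CC=C)c(OC(=C)c2cc(OCc3ccccc3)ccc2OC)cc1OCc1ccccc1 | intermediate
17 | 7-(benzyloxy)-2-[5-(benzyloxy)-2-methoxyphenyl]-6-[(1R)-3-[4-(benzyloxy)-2-methoxyphenyl]-1-[4-(benzyloxy)phenyl]propyl]-4H-chromene | COc1cc(OCc2ccccc2)ccc1CC[C@H](c1ccc(OCc2ccccc2)cc1)c1cc2c(cc1OCc1ccccc1)OC(c1cc(OCc3ccccc3)ccc1OC)=CC2 | intermediate
18 | (2S)-7-(benzyloxy)-2-[5-(benzyloxy)-2-methoxyphenyl]-6-[(1R)-3-[4-(benzyloxy)-2-methoxyphenyl]-1-[4-(benzyloxy)phenyl]propyl]-3,4-dihydro-2H-chromene | COc1cc(OCc2ccccc2)ccc1CC[C@H](c1ccc(OCc2ccccc2)cc1)c1cc2c(cc1OCc1ccccc1)O[C@H](c1cc(OCc3ccccc3)ccc1OC)CC2 | intermediate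
19 | (2S)-6-[(1R)-3-(4-hydroxy-2-methoxyphenyl)-1-(4-hydroxyphenyl)propyl]-2-(5-hydroxy-2-methoxyphenyl)-3,4-dihydro-2H-chromen-7-ol | COc1cc(O)ccc1CC[C@H](c1ccc(O)cc1)c1cc2c(cc1O)O[C@H](c1cc(O)ccc1OC)CC2 | target

Total step count: 14.
Longest linear sequence: 10 steps (steps 1, 2, 4, 5, 6, 10, 11, 12, 13 and 14, from 1 to 19).

The three steps most likely to fail

Step 12. The methylenation may proceed while the titanium-mediated ring closure stalls at the hindered 1,1-disubstituted enol ether. The titanium alkylidene may also decompose at reflux, the olefin may migrate out of the allylic position and divert the closure to a five-membered ring, or the acid-labile enol ether may hydrolyse during isolation. The fallback gives up the one-pot titanium relay and separates the two events, with a different metal closing the ring. It sets out from 15, which is only methylenated with dimethyltitanocene Cp2TiMe2 (toluene, 65 °C), and enol ether 16 is isolated on basic alumina. The ring is then closed in a discrete catalytic diene ring-closing metathesis with second-generation Grubbs catalyst RuCl2(=CHPh)(H2IMes)(PCy3) in toluene at 70 °C. This comes back to the route at 17 and makes no compound outside the list.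

Step 13. Hydrogen uptake at the trisubstituted enol ether carrying an ortho-methoxyaryl group may be slow or poorly face-selective. The acidic cationic iridium hydride may also promote double-bond migration or hydrolysis before reduction. The fallback sets out from 17 and closes the ring at O1–C2 with a stereocentre made beforehand. Mild acid hydrolysis of the enol ether (aq. HCl, THF) should open it to 1-[5-(benzyloxy)-2-methoxyphenyl]-3-[4-(benzyloxy)-5-[(1R)-3-[4-(benzyloxy)-2-methoxyphenyl]-1-[4-(benzyloxy)phenyl]propyl]-2-hydroxyphenyl]propan-1-one F1. Corey–Bakshi–Shibata reduction of this aryl ketone ((S)-2-methyl-CBS-oxazaborolidine, excess BH3·SMe2, THF) should give the (1R)-configured benzylic alcohol F2. Mitsunobu cyclisation (PPh3, DIAD, THF, 0 °C) displaces the activated hydroxyl group by the phenol with inversion and comes back to the route at 18.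

Step 5. Insertion into the electron-rich, ortho-alkoxy-substituted β-aryl enone may be slow, so that protodeboronation of the boronic acid competes, and facial control may be incomplete. The fallback sets out from 6 and makes the stereocentre by asymmetric hydride delivery instead of asymmetric aryl delivery. Heck arylation of the chalcone with 1-(benzyloxy)-4-iodobenzene (Pd(OAc)2, n-Bu4NCl, NaHCO3, DMF, 80 °C; the aryl iodide should react well before the ring A bromide) should give the (Z)-β,β-diaryl enone F3 by syn-carbopalladation and syn-β-hydride elimination. CuH-catalysed asymmetric conjugate reduction (Cu(OAc)2, DTBM-SEGPHOS in the enantiomer that gives 3R, polymethylhydrosiloxane, t-BuOH, toluene) then comes back to the route at 8. The catalyst has to distinguish the twisted ortho-substituted ring A from the para-substituted ring D.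

Further compounds

F0 | step 12 | none | none
F1 | step 13 | 1-[5-(benzyloxy)-2-methoxyphenyl]-3-[4-(benzyloxy)-5-[(1R)-3-[4-(benzyloxy)-2-methoxyphenyl]-1-[4-(benzyloxy)phenyl]propyl]-2-hydroxyphenyl]propan-1-one | COc1cc(OCc2ccccc2)ccc1CC[C@H](c1ccc(OCc2ccccc2)cc1)c1cc(CCC(=O)c2cc(OCc3ccccc3)ccc2OC)c(O)cc1OCc1ccccc1
F2 | step 13 | (1R)-1-[5-(benzyloxy)-2-methoxyphenyl]-3-[4-(benzyloxy)-5-[(1R)-3-[4-(benzyloxy)-2-methoxyphenyl]-1-[4-(benzyloxy)phenyl]propyl]-2-hydroxyphenyl]propan-1-ol | COc1cc(OCc2ccccc2)ccc1CC[C@H](c1ccc(OCc2ccccc2)cc1)c1cc(CC[C@@H](O)c2cc(OCc3ccccc3)ccc2OC)c(O)cc1OCc1ccccc1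
F3 | step 5 | (Z)-3-[2-(benzyloxy)-5-bromo-4-(methoxymethoxy)phenyl]-1-[4-(benzyloxy)-2-methoxyphenyl]-3-[4-(benzyloxy)phenyl]prop-2-en-1-one | COc1cc(OCc2ccccc2)ccc1C(=O)/C=C(/c1ccc(OCc2ccccc2)cc1)c1cc(Br)c(OCOC)cc1OCc1ccccc1
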